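**Retrosynthetic overview**

- Pterocarpan numbering is used: ring A (C1–C4a, C11b) carries O3 and the 2,2-dimethyldihydropyran fused at C1–C2, ring B holds O5/C6/C6a, ring C holds O11/C11a, ring D (C6b–C10a) carries the 9-OMe.
- Feature: C11a is a benzylic ether CH between O11 and ring A carbon C11b, and it lies five atoms from C6a once ring D carries a diazoacetate at C6b. C6a–C11a is therefore cut as a rhodium carbenoid 1,5-C–H insertion bond that closes ring C and sets both stereocentres.
- Ring B is cut at O5–C6 (Mitsunobu after ester reduction). The insertion precursor 16 is cut at O11–C11a into ring A benzyl alcohol 9 and ring D phenol 14.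
- 9 comes from 2,4,6-trihydroxybenzaldehyde (para silylation, propargyl ether and Claisen to the chromene, hydrogenation, pivaloylation, reduction). 14 comes from 3-methoxyphenol and methyl glyoxylate (ortho-hydroxyalkylation, ionic hydrogenation).
- Ring order: dimethylpyran ring on ring A (step 3), ring C (step 11), ring B (step 13).

Key step: step 11

Remark: Rh2(R-PTTL)4 is assumed to give the (2S,3R) ester 17 from 16; if a trial shows the mirror image, Rh2(S-PTTL)4 is used in step 11 and nothing else changes.

**Route**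

Step 1
Reactants: 1 2,4,6-trihydroxybenzaldehyde
Product: 2 2,6-dihydroxy-4-[(triisopropylsilyl)oxy]benzaldehyde
Conditions: TIPSCl (1.0 equiv), imidazole, DMF, −20 → 0 °C
Reagents that add atoms: chlorotriisopropylsilane, CC(C)[Si](Cl)(C(C)C)C(C)C
Why: Selective O-silylation; the 4-OH para to the formyl group is the most acidic hydroxyl, is not held in a hydrogen bond and has no ortho substituent, so the bulky silyl chloride should go there first.

Step 2
Reactants: 2 2,6-dihydroxy-4-[(triisopropylsilyl)oxy]benzaldehyde; 3 3-chloro-3-methylbut-1-yne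
Product: 4 2-hydroxy-6-[(2-methylbut-3-yn-2-yl)oxy]-4-[(triisopropylsilyl)oxy]benzaldehyde
Conditions: 3 (1.1 equiv), DBU, CuCl2·2H2O (1 mol%), MeCN, 0 °C
Reagents that add atoms: none
Why: Copper-catalysed O-propargylation of a phenoxide by a tertiary propargylic chloride; the two hydroxyls are equivalent, and after the first is etherified the other is locked in the hydrogen bond to the formyl oxygen, which should hold the reaction at the mono-ether.

Step 3
Reactants: 4 2-hydroxy-6-[(2-methylbut-3-yn-2-yl)oxy]-4-[(triisopropylsilyl)oxy]benzaldehyde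
Product: 6 7-hydroxy-2,2-dimethyl-5-[(triisopropylsilyl)oxy]-2H-chromene-8-carbaldehyde, via ortho-allenylphenol 5 (not isolated)
Conditions: o-xylene, 140 °C
Reagents that add atoms: none
Why: Aromatic propargyl Claisen rearrangement to the only free ortho carbon (the other carries the formyl group), then 1,5-hydrogen shift and oxa-6π electrocyclisation, the standard thermal route to 2,2-dimethyl-2H-chromenes.

Step 4
Reactants: 6 7-hydroxy-2,2-dimethyl-5-[(triisopropylsilyl)oxy]-2H-chromene-8-carbaldehyde
Product: 7 7-hydroxy-2,2-dimethyl-5-[(triisopropylsilyl)oxy]chroman-8-carbaldehyde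
Conditions: H2 (1 atm), 10% Pd/C, EtOAc, rt
Reagents that add atoms: none
Why: Heterogeneous hydrogenation of the styrene-type chromene double bond; the hydrogen-bonded, doubly ortho-substituted aldehyde and the aryl silyl ether should be left alone in ethyl acetate at 1 atm.

Step 5
Reactants: 7 7-hydroxy-2,2-dimethyl-5-[(triisopropylsilyl)oxy]chroman-8-carbaldehyde
Product: 8 8-formyl-2,2-dimethyl-5-[(triisopropylsilyl)oxy]chroman-7-yl pivalate
Conditions: PivCl, Et3N, DMAP (cat.), CH2Cl2, 0 °C → rt
Reagents that add atoms: pivaloyl chloride, CC(C)(C)C(=O)Cl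
Why: DMAP-catalysed O-acylation of the one remaining phenol; the pivalate is slow to migrate and later falls to LiAlH4 in the same operation as the ester reduction.

Step 6
Reactants: 8 8-formyl-2,2-dimethyl-5-[(triisopropylsilyl)oxy]chroman-7-yl pivalate
Product: 9 8-(hydroxymethyl)-2,2-dimethyl-5-[(triisopropylsilyl)oxy]chroman-7-yl pivalate
Conditions: NaBH4, THF–MeOH, −20 °C; pH 7 buffer
Reagents that add atoms: none
Why: Borohydride reduction of the aryl aldehyde; the hindered aryl pivalate and the silyl ether survive, and the low temperature and neutral quench keep the pivaloyl group from shifting to the new benzylic oxygen.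

Step 7
Reactants: 10 3-methoxyphenol; 11 methyl glyoxylate
Product: 13 methyl 2-hydroxy-2-(2-hydroxy-4-methoxyphenyl)acetate (racemic), via trichlorotitanium 3-methoxyphenoxide 12 (not isolated)
Conditions: TiCl4 (1.0 equiv), CH2Cl2, −30 °C; then 11 (freshly distilled), −30 → 0 °C; H2O
Reagents that add atoms: none
Why: ortho-Selective Friedel–Crafts hydroxyalkylation; the titanium phenoxide binds the glyoxylate and delivers it through a six-membered chelate to an ortho carbon, and C6 (para to OMe, unhindered) is favoured over C2 between the two oxygens; the carbinol centre is racemic and is removed in step 8.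

Step 8
Reactants: 13 methyl 2-hydroxy-2-(2-hydroxy-4-methoxyphenyl)acetate
Product: 14 methyl 2-(2-hydroxy-4-methoxyphenyl)acetate
Conditions: Et3SiH (3 equiv), TFA, CH2Cl2, 0 °C → rt
Reagents that add atoms: none
Why: Ionic hydrogenation; the benzylic hydroxyl, ortho and para to oxygen donors, ionises in TFA and the cation is reduced by the silane, while the methyl ester and aryl methyl ether are inert.

Step 9
Reactants: 9 8-(hydroxymethyl)-2,2-dimethyl-5-[(triisopropylsilyl)oxy]chroman-7-yl pivalate; 14 methyl 2-(2-hydroxy-4-methoxyphenyl)acetate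
Product: 15 methyl 2-[2-({2,2-dimethyl-7-(pivaloyloxy)-5-[(triisopropylsilyl)oxy]chroman-8-yl}methoxy)-4-methoxyphenyl]acetate
Conditions: PPh3, DIAD, THF, 0 °C → rt
Reagents that add atoms: none
Why: Mitsunobu etherification forms O11–C11a; the phenol of 14 is the acidic partner and displaces the oxyphosphonium ion of the primary benzylic alcohol under neutral conditions that spare pivalate, silyl ether and methyl ester.

Step 10
Reactants: 15 methyl 2-[2-({2,2-dimethyl-7-(pivaloyloxy)-5-[(triisopropylsilyl)oxy]chroman-8-yl}methoxy)-4-methoxyphenyl]acetate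
Product: 16 methyl 2-diazo-2-[2-({2,2-dimethyl-7-(pivaloyloxy)-5-[(triisopropylsilyl)oxy]chroman-8-yl}methoxy)-4-methoxyphenyl]acetate
Conditions: p-ABSA, DBU, MeCN, 0 °C → rt
Reagents that add atoms: 4-acetamidobenzenesulfonyl azide, CC(=O)Nc1ccc(cc1)S(=O)(=O)N=[N+]=[N-]
Why: Regitz diazo transfer; DBU forms the arylacetate enolate, which takes the terminal N2 unit of the sulfonyl azide, the standard entry to aryldiazoacetates; the hindered aryl pivalate should survive DBU at room temperature.

Step 11
Reactants: 16 methyl 2-diazo-2-[2-({2,2-dimethyl-7-(pivaloyloxy)-5-[(triisopropylsilyl)oxy]chroman-8-yl}methoxy)-4-methoxyphenyl]acetate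
Product: 17 methyl (2S,3R)-2-{2,2-dimethyl-7-(pivaloyloxy)-5-[(triisopropylsilyl)oxy]chroman-8-yl}-6-methoxy-2,3-dihydrobenzofuran-3-carboxylate (cis)
Conditions: Rh2(R-PTTL)4 (2 mol%), toluene, −60 °C, slow addition of 16
Reagents that add atoms: none
Why: Loss of N2 from 16 at the divalent rhodium dimer gives a donor/acceptor rhodium carbenoid at the future C6a, which takes the ether-activated benzylic hydrogen on C11a in a concerted, asynchronous, hydride-transfer-like three-centre transition state and forms C6a–C11a; the closest known reaction type is the enantioselective intramolecular 1,5-C–H insertion of ortho-benzyloxy aryldiazoacetates to cis-2-aryl-2,3-dihydrobenzofuran-3-carboxylates under N-phthaloyl amino acid rhodium carboxylates. Ring C closes as a five-membered ring in the 1,5-insertion mode, the new ring being made of the carbenoid carbon, C6b, C10a, O11 and C11a. C6a is set by the carbenoid face that the chiral N-phthaloyl-tert-leucinate ligands leave open, and C11a by which of the two enantiotopic benzylic hydrogens is presented to that face; the cis relation should follow as the kinetic outcome of the compact transition state. The step needs site selectivity, which the substrate secures because the only C–H five atoms from the carbenoid is the doubly activated O–CH2–aryl group (silyl and pivaloyl C–H bonds are remote and unactivated), and chemoselectivity against oxonium ylide formation, which is secured because the ether oxygen could only close a four-membered ring. Low temperature and slow addition hold back carbenoid dimerisation, and the O5 pivalate lowers the donor strength of ring A so that the benzylic ether of the product should not ionise and epimerise.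

Step 12
Reactants: 17 methyl (2S,3R)-2-{2,2-dimethyl-7-(pivaloyloxy)-5-[(triisopropylsilyl)oxy]chroman-8-yl}-6-methoxy-2,3-dihydrobenzofuran-3-carboxylate
Product: 18 8-[(2S,3S)-3-(hydroxymethyl)-6-methoxy-2,3-dihydrobenzofuran-2-yl]-2,2-dimethyl-5-[(triisopropylsilyl)oxy]chroman-7-ol (cis)
Conditions: LiAlH4, THF, −20 → 0 °C; aq. potassium sodium tartrate
Reagents that add atoms: none
Why: Hydride reduction of the methyl ester to the primary alcohol and reductive cleavage of the aryl pivalate in one operation; reduction is faster than enolisation, so the cis C6a centre should be kept, and the aryl triisopropylsilyl ether survives at this temperature.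

Step 13
Reactants: 18 8-[(2S,3S)-3-(hydroxymethyl)-6-methoxy-2,3-dihydrobenzofuran-2-yl]-2,2-dimethyl-5-[(triisopropylsilyl)oxy]chroman-7-ol
Product: 19 (6aS,11aS)-9-methoxy-3-[(triisopropylsilyl)oxy]pterocarpan with a 2,2-dimethyl-3,4-dihydro-2H-pyran ring fused across C1–C2 (ring oxygen on C1)
Conditions: PPh3, DIAD, THF (dilute), 0 °C → rt
Reagents that add atoms: none
Why: Intramolecular Mitsunobu etherification; the O5 phenol displaces the primary oxyphosphonium ion at C6 (6-exo-tet) and closes ring B, neither stereocentre takes part, and the cis relation set in step 11 is what allows the closure.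

Step 14
Reactants: 19 (6aS,11aS)-9-methoxy-3-[(triisopropylsilyl)oxy]pterocarpan with the C1–C2 fused 2,2-dimethyldihydropyran ring
Product: 20 (6aS,11aS)-3-hydroxy-9-methoxypterocarpan with a 2,2-dimethyl-3,4-dihydro-2H-pyran ring fused across C1–C2 (ring oxygen on C1), CNP0207547.1
Conditions: Bu4NF, AcOH, THF, 0 °C
Reagents that add atoms: none
Why: Fluoride cleavage of the aryl silyl ether; the acetic acid buffer keeps the C3 phenoxide, para to C11a, from opening the benzylic ether, and the cis ring fusion is in any case the only strain-free way for that ether to re-close.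

**Compound list**

1 | 2,4,6-trihydroxybenzaldehyde | O=Cc1c(O)cc(O)cc1O | starting material
2 | 2,6-dihydroxy-4-[(triisopropylsilyl)oxy]benzaldehyde | O=Cc1c(O)cc(O[Si](C(C)C)(C(C)C)C(C)C)cc1O | intermediate
3 | 3-chloro-3-methylbut-1-yne | CC(C)(Cl)C#C | starting material
4 | 2-hydroxy-6-[(2-methylbut-3-yn-2-yl)oxy]-4-[(triisopropylsilyl)oxy]benzaldehyde | O=Cc1c(O)cc(O[Si](C(C)C)(C(C)C)C(C)C)cc1OC(C)(C)C#C | intermediate
5 | 2,6-dihydroxy-3-(3-methylbuta-1,2-dien-1-yl)-4-[(triisopropylsilyl)oxy]benzaldehyde (ortho-allenylphenol, not isolated) | O=Cc1c(O)cc(O[Si](C(C)C)(C(C)C)C(C)C)c(C=C=C(C)C)c1O | intermediate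
6 | 7-hydroxy-2,2-dimethyl-5-[(triisopropylsilyl)oxy]-2H-chromene-8-carbaldehyde | O=Cc1c(O)cc(O[Si](C(C)C)(C(C)C)C(C)C)c2c1OC(C)(C)C=C2 | intermediate
7 | 7-hydroxy-2,2-dimethyl-5-[(triisopropylsilyl)oxy]chroman-8-carbaldehyde | O=Cc1c(O)cc(O[Si](C(C)C)(C(C)C)C(C)C)c2c1OC(C)(C)CC2 | intermediate
8 | 8-formyl-2,2-dimethyl-5-[(triisopropylsilyl)oxy]chroman-7-yl pivalate | O=Cc1c(OC(=O)C(C)(C)C)cc(O[Si](C(C)C)(C(C)C)C(C)C)c2c1OC(C)(C)CC2 | intermediate
9 | 8-(hydroxymethyl)-2,2-dimethyl-5-[(triisopropylsilyl)oxy]chroman-7-yl pivalate | OCc1c(OC(=O)C(C)(C)C)cc(O[Si](C(C)C)(C(C)C)C(C)C)c2c1OC(C)(C)CC2 | intermediate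
10 | 3-methoxyphenol | COc1cccc(O)c1 | starting material
11 | methyl glyoxylate | COC(=O)C=O | starting material
12 | trichlorotitanium 3-methoxyphenoxide (not isolated) | COc1cccc(O[Ti](Cl)(Cl)Cl)c1 | intermediate
13 | methyl 2-hydroxy-2-(2-hydroxy-4-methoxyphenyl)acetate (racemic) | COC(=O)C(O)c1ccc(OC)cc1O | intermediate
14 | methyl 2-(2-hydroxy-4-methoxyphenyl)acetate | COC(=O)Cc1ccc(OC)cc1O | intermediate
15 | methyl 2-[2-({2,2-dimethyl-7-(pivaloyloxy)-5-[(triisopropylsilyl)oxy]chroman-8-yl}methoxy)-4-methoxyphenyl]acetate | COC(=O)Cc1ccc(OC)cc1OCc1c(OC(=O)C(C)(C)C)cc(O[Si](C(C)C)(C(C)C)C(C)C)c2c1OC(C)(C)CC2 | intermediate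
16 | methyl 2-diazo-2-[2-({2,2-dimethyl-7-(pivaloyloxy)-5-[(triisopropylsilyl)oxy]chroman-8-yl}methoxy)-4-methoxyphenyl]acetate | COc1ccc(C(=[N+]=[N-])C(=O)OC)c(c1)OCc1c(OC(=O)C(C)(C)C)cc(O[Si](C(C)C)(C(C)C)C(C)C)c2c1OC(C)(C)CC2 | intermediate
17 | methyl (2S,3R)-2-{2,2-dimethyl-7-(pivaloyloxy)-5-[(triisopropylsilyl)oxy]chroman-8-yl}-6-methoxy-2,3-dihydrobenzofuran-3-carboxylate (cis) | COc1ccc2c(c1)O[C@H](c1c(OC(=O)C(C)(C)C)cc(O[Si](C(C)C)(C(C)C)C(C)C)c3c1OC(C)(C)CC3)[C@@H]2C(=O)OC | intermediate
18 | 8-[(2S,3S)-3-(hydroxymethyl)-6-methoxy-2,3-dihydrobenzofuran-2-yl]-2,2-dimethyl-5-[(triisopropylsilyl)oxy]chroman-7-ol (cis) | COc1ccc2c(c1)O[C@H](c1c(O)cc(O[Si](C(C)C)(C(C)C)C(C)C)c3c1OC(C)(C)CC3)[C@@H]2CO | intermediate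
19 | (6aS,11aS)-9-methoxy-3-[(triisopropylsilyl)oxy]pterocarpan with the 2,2-dimethyldihydropyran ring fused at C1–C2 (oxygen on C1) | COc1ccc2c(c1)O[C@@H]1c3c(cc(O[Si](C(C)C)(C(C)C)C(C)C)c4c3OC(C)(C)CC4)OC[C@H]21 | intermediate
20 | (6aS,11aS)-3-hydroxy-9-methoxypterocarpan with the 2,2-dimethyldihydropyran ring fused at C1–C2 (oxygen on C1), CNP0207547.1 | COc1ccc2c(c1)O[C@@H]1c3c(cc(O)c4c3OC(C)(C)CC4)OC[C@H]21 | target

**Step count and risks**

Total: 14 steps. Longest linear sequence: 12 steps (steps 1–6, then 9–14).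

Steps most likely to fail:

1. Step 11. The carbenoid must insert next to a ring A that carries two ortho oxygens; what may go wrong is poor discrimination between the enantiotopic benzylic hydrogens, erosion of the cis ratio, or diversion of the carbenoid into dimerisation. The fallback makes C6a–C11a by a polar, auxiliary-controlled aldol addition; it sets out from 14 and 8 and comes back at 19.
   - Phenol 14 would be protected (MOMCl, iPr2NEt) to methyl 2-[4-methoxy-2-(methoxymethoxy)phenyl]acetate F1.
   - Saponification (LiOH, THF–H2O) would give 2-[4-methoxy-2-(methoxymethoxy)phenyl]acetic acid F2.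
   - Coupling to (R)-4-benzyloxazolidin-2-one (PivCl, Et3N; then the lithiated oxazolidinone) would give (R)-4-benzyl-3-{2-[4-methoxy-2-(methoxymethoxy)phenyl]acetyl}oxazolidin-2-one F3.
   - Enolisation with Bu2BOTf/iPr2NEt and addition to aldehyde 8 should give the Evans syn aldol adduct, the (2R,3R)-3-hydroxy-2,3-diarylpropanoyl imide F4, with the future C6a fixed by the auxiliary.
   - LiAlH4 would remove auxiliary and pivalate to give 8-{(1R,2S)-1,3-dihydroxy-2-[4-methoxy-2-(methoxymethoxy)phenyl]propyl}-2,2-dimethyl-5-[(triisopropylsilyl)oxy]chroman-7-ol F5.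
   - Mitsunobu closure of ring B through the primary alcohol (PPh3, DIAD) would give the (3S,4R)-trans-isoflavan-4-ol, 3-[4-methoxy-2-(methoxymethoxy)phenyl]-7-[(triisopropylsilyl)oxy]chroman-4-ol with the dimethyldihydropyran ring fused at C5–C6, F6.
   - Dilute HCl in MeOH would remove the MOM group and close ring C through the benzylic cation at C11a, which can only be captured by O11 in the cis-fused sense, to give 19. The carbinol configuration from the aldol is lost here and does not matter.

2. Step 1. What may go wrong is incomplete discrimination between the para hydroxyl and the non-hydrogen-bonded ortho hydroxyl, giving bis-silylation or silyl scrambling. This fallback also removes the need for mono-selectivity in step 2. It sets out from 1 and comes back at 6.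
   - MOMCl (2.2 equiv) and iPr2NEt would protect the two more reactive hydroxyls and leave only the hydrogen-bonded one, giving 2-hydroxy-4,6-bis(methoxymethoxy)benzaldehyde F7.
   - Propargylation with 3 (DBU, CuCl2 cat.) would give 2,4-bis(methoxymethoxy)-6-[(2-methylbut-3-yn-2-yl)oxy]benzaldehyde F8.
   - Heating in o-xylene would give 5,7-bis(methoxymethoxy)-2,2-dimethyl-2H-chromene-8-carbaldehyde F9.
   - HCl in MeOH would free 5,7-dihydroxy-2,2-dimethyl-2H-chromene-8-carbaldehyde F10.
   - TIPSCl/imidazole should then silylate only the 5-OH, since the 7-OH is hydrogen-bonded to the formyl group, and give 6.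

3. Step 9. What may go wrong is ionisation of the benzylic oxyphosphonium ion (ring A has three oxygen donors) ahead of displacement, leading to C-benzylation of the electron-rich phenol and oligomers, or a pivaloyl shift onto the benzylic oxygen. The fallback replaces the redox condensation by a Williamson alkylation; it sets out from 9 and comes back at 15. MsCl/Et3N in CH2Cl2 at −20 °C would convert 9 into 8-(chloromethyl)-2,2-dimethyl-5-[(triisopropylsilyl)oxy]chroman-7-yl pivalate F11, which would be used crude to alkylate the caesium phenoxide of 14 (Cs2CO3, DMF, 0 °C) at oxygen to give 15.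

**Further compounds**

F1 | step 11 | methyl 2-[4-methoxy-2-(methoxymethoxy)phenyl]acetate | COCOc1cc(OC)ccc1CC(=O)OC
F2 | step 11 | 2-[4-methoxy-2-(methoxymethoxy)phenyl]acetic acid | COCOc1cc(OC)ccc1CC(=O)O
F3 | step 11 | (R)-4-benzyl-3-{2-[4-methoxy-2-(methoxymethoxy)phenyl]acetyl}oxazolidin-2-one | COCOc1cc(OC)ccc1CC(=O)N1[C@H](Cc2ccccc2)COC1=O
F4 | step 11 | (R)-4-benzyl-3-[(2R,3R)-3-{2,2-dimethyl-7-(pivaloyloxy)-5-[(triisopropylsilyl)oxy]chroman-8-yl}-3-hydroxy-2-[4-methoxy-2-(methoxymethoxy)phenyl]propanoyl]oxazolidin-2-one | O=C(N1[C@H](Cc2ccccc2)COC1=O)[C@H](c1ccc(OC)cc1OCOC)[C@@H](O)c1c(OC(=O)C(C)(C)C)cc(O[Si](C(C)C)(C(C)C)C(C)C)c2c1OC(C)(C)CC2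
F5 | step 11 | 8-{(1R,2S)-1,3-dihydroxy-2-[4-methoxy-2-(methoxymethoxy)phenyl]propyl}-2,2-dimethyl-5-[(triisopropylsilyl)oxy]chroman-7-ol | OC[C@H](c1ccc(OC)cc1OCOC)[C@@H](O)c1c(O)cc(O[Si](C(C)C)(C(C)C)C(C)C)c2c1OC(C)(C)CC2
F6 | step 11 | (3S,4R)-trans-3-[4-methoxy-2-(methoxymethoxy)phenyl]-7-[(triisopropylsilyl)oxy]chroman-4-ol with the 2,2-dimethyldihydropyran ring fused at C5–C6 (oxygen on C5) | O[C@H]1c2c(cc(O[Si](C(C)C)(C(C)C)C(C)C)c3c2OC(C)(C)CC3)OC[C@@H]1c1ccc(OC)cc1OCOC
F7 | step 1 | 2-hydroxy-4,6-bis(methoxymethoxy)benzaldehyde | O=Cc1c(O)cc(OCOC)cc1OCOC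
F8 | step 1 | 2,4-bis(methoxymethoxy)-6-[(2-methylbut-3-yn-2-yl)oxy]benzaldehyde | O=Cc1c(OCOC)cc(OCOC)cc1OC(C)(C)C#C
F9 | step 1 | 5,7-bis(methoxymethoxy)-2,2-dimethyl-2H-chromene-8-carbaldehyde | O=Cc1c(OCOC)cc(OCOC)c2c1OC(C)(C)C=C2
F10 | step 1 | 5,7-dihydroxy-2,2-dimethyl-2H-chromene-8-carbaldehyde | O=Cc1c(O)cc(O)c2c1OC(C)(C)C=C2
F11 | step 9 | 8-(chloromethyl)-2,2-dimethyl-5-[(triisopropylsilyl)oxy]chroman-7-yl pivalate | ClCc1c(OC(=O)C(C)(C)C)cc(O[Si](C(C)C)(C(C)C)C(C)C)c2c1OC(C)(C)CC2
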